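**Assumption:** the stereochemistry is exactly as in the given SMILES, and umbelliferone is 7-hydroxycoumarin. The three building blocks (3, 5, 14) and the small reagents are purchased.

## Retrosynthetic overview
1. The aryl ether comes from Mitsunobu coupling of 7-hydroxycoumarin with a primary alcohol. The CH2CH2CO2H chain is carried as a CH2CH2CH2OTBDPS group and oxidised to the acid last.
2. The ring CH–CH2OH comes from one-carbon homologation (Wittig–MOM) of a cyclopentanone. That centre is set by aldehyde equilibration, with the CH2OH trans to the ring methyl.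
3. The ring CH–CH3 comes from face-selective hydrogenation of an α-methylene ketone. H2 adds from the face opposite the two cis substituents, so the new methyl lands on the crowded face.
4. The vicinal quaternary C(Me)(chain) and C(isobutenyl) diad comes from one pot: asymmetric Cu-catalysed 1,4-addition of isobutenyl Grignard to a 2-alkylcyclopentenone, then MeI trapping anti to the new substituent.
5. No ring is formed in the route. The cyclopentane comes from commercial cyclopentenone (via iodination and Negishi coupling), and the coumarin comes from commercial umbelliferone.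

## Route

**Step 1**
Reactants: 1 (cyclopent-2-en-1-one)
Product: 2 (2-iodocyclopent-2-en-1-one)
Conditions: I2, pyridine, CH2Cl2/CCl4, 0 °C → rt
Reagents that add atoms: iodine, II
Why: Johnson α-iodination (conjugate addition of pyridine, iodination, elimination) puts a cross-coupling handle at C2, and no stereocentre is formed.

**Step 2**
Reactants: 2; 3 ((3-bromopropoxy)-tert-butyldiphenylsilane)
Product: 4 (2-[3-(TBDPSO)propyl]cyclopent-2-en-1-one)
Conditions: (i) 3, Zn, LiCl, THF, 40 °C (gives the alkylzinc bromide); (ii) 2, Pd(PPh3)4 (5 mol%), THF, 50 °C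
Reagents that add atoms: 3, BrCCCO[Si](c1ccccc1)(c1ccccc1)C(C)(C)C (supplies the silyl-protected propyl chain)
Why: Negishi coupling of a primary alkylzinc with a vinyl iodide installs the three-carbon chain that becomes CH2CH2CO2H.

**Step 3**
Reactants: 4; 5 (2-methylprop-1-en-1-ylmagnesium bromide)
Product: 6 ((2R,3S)-2-methyl-3-(2-methylprop-1-en-1-yl)-2-[3-(TBDPSO)propyl]cyclopentan-1-one)
Conditions: 5, CuBr·SMe2 (10 mol%), (R,S)-Josiphos-type ligand (12 mol%), MTBE, –78 °C; then HMPA, MeI, –78 → 0 °C
Reagents that add atoms: 5, CC(C)=C[Mg]Br (isobutenyl group); iodomethane, CI (ring methyl)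
Why: Proposed new method: the chiral Cu–alkenyl species adds to one enantiotopic face of the enone β-carbon (setting C3 = S). The tetrasubstituted Mg-enolate is then methylated anti to the new neighbouring isobutenyl group, so the quaternary C2 (R) has Me trans and the propyl chain cis to isobutenyl, as in the target. The closest precedents are Feringa/Alexakis Cu-catalysed asymmetric conjugate addition with enolate trapping and Noyori's three-component prostaglandin coupling.

**Step 4**
Reactants: 6; 7 (Eschenmoser's salt)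
Product: 8 (α-methylene ketone)
Conditions: LiHMDS, THF, –78 °C; then 7; then MeI; then DBU, CH2Cl2, rt
Reagents that add atoms: 7, C=[N+](C)C.[I-] (supplies the =CH2)
Why: the quaternary C2 leaves only one enolisable α-carbon, so Mannich aminomethylation, quaternisation and Hofmann-type elimination give the exocyclic enone regiospecifically; this is a standard α-methylenation.

**Step 5**
Reactants: 8
Product: 9 ((2R,3S,5S)-2,5-dimethyl-3-(2-methylprop-1-en-1-yl)-2-[3-(TBDPSO)propyl]cyclopentan-1-one)
Conditions: H2 (1 atm), RhCl(PPh3)3 (10 mol%), PhH/EtOH, rt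
Reagents that add atoms: none
Why: the homogeneous catalyst reduces the 1,1-disubstituted exocyclic alkene but not the trisubstituted isobutenyl. H2 is delivered to C5 from the face carrying only the quaternary methyl, anti to the cis-disposed isobutenyl and propyl chain, so the new methyl ends up on the more hindered face. This is the same logic as hydrogenation of 16-methylene-17-ketosteroids.

**Step 6**
Reactants: 9; 10 ((methoxymethyl)triphenylphosphonium chloride)
Product: 11 (methoxymethylene enol ether, E/Z mixture)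
Conditions: 10, KOtBu, THF, 0 °C → 40 °C
Reagents that add atoms: 10, COC[P+](c1ccccc1)(c1ccccc1)c1ccccc1.[Cl-] (supplies =CH–OMe)
Why: Wittig methoxymethylenation is a known one-carbon homologation that tolerates hindered ketones when an excess of ylide is used, and it creates no new stereocentre at this stage.

**Step 7**
Reactants: 11
Product: 12 ((1R,2R,3S,5S)-2-[3-(TBDPSO)propyl]-2,5-dimethyl-3-(2-methylprop-1-en-1-yl)cyclopentane-1-carbaldehyde)
Conditions: 1 M aq. HCl, THF, 40 °C
Reagents that add atoms: water, O
Why: enol-ether hydrolysis gives the aldehyde. Acid-catalysed enolisation equilibrates its α-centre to the thermodynamic isomer, with CHO trans to the C5 methyl and cis to the smaller quaternary methyl. TBDPS survives aqueous acid, and any minor C1 epimer is removed at 13.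

**Step 8**
Reactants: 12
Product: 13 (primary alcohol, [(1R,2R,3S,5S)-2-[3-(TBDPSO)propyl]-2,5-dimethyl-3-(2-methylprop-1-en-1-yl)cyclopentyl]methanol)
Conditions: NaBH4, MeOH/THF, 0 °C
Reagents that add atoms: none
Why: chemoselective hydride reduction of the aldehyde with no stereochemical change.

**Step 9**
Reactants: 13; 14 (7-hydroxycoumarin)
Product: 15 (aryl ether, TBDPS-protected)
Conditions: 14, PPh3, DIAD, THF, 0 °C → rt
Reagents that add atoms: 14, O=c1ccc2ccc(O)cc2o1 (supplies the coumarinyloxy group)
Why: Mitsunobu etherification; the acidic phenol (pKa about 8) alkylates at the primary carbon, so no stereocentre is touched.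

**Step 10**
Reactants: 15
Product: 16 (free primary alcohol)
Conditions: TBAF/AcOH (1:1), THF, rt
Reagents that add atoms: none
Why: fluoride cleaves the silyl ether. The AcOH buffer protects the coumarin lactone from ring-opening.

**Step 11**
Reactants: 16
Product: 17 (3-[(1R,2R,3S,5S)-1,3-dimethyl-5-(2-methylprop-1-en-1-yl)-2-{[(2-oxo-2H-chromen-7-yl)oxy]methyl}cyclopentyl]propanal)
Conditions: Dess–Martin periodinane, NaHCO3, CH2Cl2, rt
Reagents that add atoms: none
Why: mild, neutral oxidation of the primary alcohol; the alkene and coumarin are untouched and there is no α-stereocentre to epimerise.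

**Step 12**
Reactants: 17
Product: 18 (ferulsinaic acid)
Conditions: NaClO2, NaH2PO4, 2-methyl-2-butene, t-BuOH/H2O, rt
Reagents that add atoms: sodium chlorite, [Na+].[O-]Cl=O (supplies the carboxyl oxygen)
Why: Pinnick oxidation; the alkene scavenger protects the trisubstituted alkene from HOCl, and the conditions are mildly acidic so the coumarin is not opened.

## Compound list
1 | cyclopent-2-en-1-one | O=C1C=CCC1 | starting material
2 | 2-iodocyclopent-2-en-1-one | O=C1C(I)=CCC1 | intermediate
3 | (3-bromopropoxy)-tert-butyldiphenylsilane | BrCCCO[Si](c1ccccc1)(c1ccccc1)C(C)(C)C | starting material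
4 | 2-[3-(TBDPSO)propyl]cyclopent-2-en-1-one | O=C1C(CCCO[Si](c2ccccc2)(c2ccccc2)C(C)(C)C)=CCC1 | intermediate
5 | 2-methylprop-1-en-1-ylmagnesium bromide | CC(C)=C[Mg]Br | starting material
6 | (2R,3S)-2-methyl-3-(2-methylprop-1-en-1-yl)-2-[3-(TBDPSO)propyl]cyclopentan-1-one | CC(C)=C[C@@H]1CCC(=O)[C@]1(C)CCCO[Si](c2ccccc2)(c2ccccc2)C(C)(C)C | intermediate
7 | N,N-dimethylmethyleneiminium iodide (Eschenmoser's salt) | C=[N+](C)C.[I-] | starting material
8 | (2R,3S)-5-methylidene-2-methyl-3-(2-methylprop-1-en-1-yl)-2-[3-(TBDPSO)propyl]cyclopentan-1-one | CC(C)=C[C@@H]1CC(=C)C(=O)[C@]1(C)CCCO[Si](c2ccccc2)(c2ccccc2)C(C)(C)C | intermediate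
9 | (2R,3S,5S)-2,5-dimethyl-3-(2-methylprop-1-en-1-yl)-2-[3-(TBDPSO)propyl]cyclopentan-1-one | CC(C)=C[C@@H]1C[C@H](C)C(=O)[C@]1(C)CCCO[Si](c2ccccc2)(c2ccccc2)C(C)(C)C | intermediate
10 | (methoxymethyl)triphenylphosphonium chloride | COC[P+](c1ccccc1)(c1ccccc1)c1ccccc1.[Cl-] | starting material
11 | (2R,3S,5S)-1-(methoxymethylidene)-2,5-dimethyl-3-(2-methylprop-1-en-1-yl)-2-[3-(TBDPSO)propyl]cyclopentane | CC(C)=C[C@@H]1C[C@H](C)C(=COC)[C@]1(C)CCCO[Si](c2ccccc2)(c2ccccc2)C(C)(C)C | intermediate
12 | (1R,2R,3S,5S)-2-[3-(TBDPSO)propyl]-2,5-dimethyl-3-(2-methylprop-1-en-1-yl)cyclopentane-1-carbaldehyde | CC(C)=C[C@@H]1C[C@H](C)[C@@H](C=O)[C@]1(C)CCCO[Si](c2ccccc2)(c2ccccc2)C(C)(C)C | intermediate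
13 | {(1R,2R,3S,5S)-2-[3-(TBDPSO)propyl]-2,5-dimethyl-3-(2-methylprop-1-en-1-yl)cyclopentyl}methanol | CC(C)=C[C@@H]1C[C@H](C)[C@@H](CO)[C@]1(C)CCCO[Si](c2ccccc2)(c2ccccc2)C(C)(C)C | intermediate
14 | 7-hydroxycoumarin (umbelliferone) | O=c1ccc2ccc(O)cc2o1 | starting material
15 | 7-({(1R,2R,3S,5S)-2-[3-(TBDPSO)propyl]-2,5-dimethyl-3-(2-methylprop-1-en-1-yl)cyclopentyl}methoxy)-2H-chromen-2-one | CC(C)=C[C@@H]1C[C@H](C)[C@@H](COc2ccc3ccc(=O)oc3c2)[C@]1(C)CCCO[Si](c2ccccc2)(c2ccccc2)C(C)(C)C | intermediate
16 | 7-({(1R,2R,3S,5S)-2-(3-hydroxypropyl)-2,5-dimethyl-3-(2-methylprop-1-en-1-yl)cyclopentyl}methoxy)-2H-chromen-2-one | CC(C)=C[C@@H]1C[C@H](C)[C@@H](COc2ccc3ccc(=O)oc3c2)[C@]1(C)CCCO | intermediate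
17 | 3-[(1R,2R,3S,5S)-1,3-dimethyl-5-(2-methylprop-1-en-1-yl)-2-{[(2-oxo-2H-chromen-7-yl)oxy]methyl}cyclopentyl]propanal | CC(C)=C[C@@H]1C[C@H](C)[C@@H](COc2ccc3ccc(=O)oc3c2)[C@]1(C)CCC=O | intermediate
18 | ferulsinaic acid, 3-[(1R,2R,3S,5S)-1,3-dimethyl-5-(2-methylprop-1-en-1-yl)-2-{[(2-oxo-2H-chromen-7-yl)oxy]methyl}cyclopentyl]propanoic acid | CC(C)=C[C@@H]1C[C@H](C)[C@@H](COc2ccc3ccc(=O)oc3c2)[C@]1(C)CCC(=O)O | target

## Totals
Total steps: 12. Longest linear sequence: 12 (1 → 2 → 4 → 6 → 8 → 9 → 11 → 12 → 13 → 15 → 16 → 17 → 18). Compound 3 is convergent, and 5, 7, 10 and 14 are purchased partners.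

## Three steps most likely to fail
1. **Step 3** (ee and diastereoselectivity of the three-component coupling).
   Fallback: stepwise route. Use Rh/chiral-diene-catalysed asymmetric 1,4-addition of isobutenylboronic acid to 4. Then do regioselective thermodynamic-enolate methylation (KHMDS, MeI) of the resulting trans ketone, and separate the diastereomers.
2. **Step 5** (face selectivity at the ring CH–CH3).
   Fallback: replace H2 with Stryker-type CuH conjugate reduction of 8, which adds hydride to the exocyclic CH2 and then protonates the enolate kinetically at the less hindered face.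
3. **Step 9** (Mitsunobu on a hindered, neopentyl-type primary alcohol).
   Fallback: convert 13 to the triflate (Tf2O, 2,6-lutidine), then displace it with 14 and Cs2CO3 in DMF at 60 °C. This is a Williamson SN2 route, not a redox condensation.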